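Compound numbers refer to the steps and the compound list below. TBS = tert-butyldimethylsilyl.

## Analysis of the target

The target is a bicyclo[3.2.1]oct-2-en-8-one. A cyclopentanone ring (C1–C8–C5–C6–C7) and a six-membered ring (C1–C2–C3–C4–C5–C8) share the bridgeheads C1 and C5 and the ketone bridge C8. The numbering is C1 (allyl bridgehead), C2=C3(OMe), C4 (OAc), C5 (methoxy bridgehead), C6 (aryl), C7 (methyl), C8 (C=O). There are five contiguous stereocentres, (1S,4S,5S,6S,7R), two of them quaternary bridgeheads. The C6 aryl group lies on the face of the C8 bridge and the C7 methyl group on the face of the C2–C4 bridge, so the two are trans; the C4 acetoxy group points to the C8 side, anti to the C5–C6 bond. The sensitive groups are the C2=C3 methyl enol ether (lost with aqueous acid), the C4 acetate (once cleaved it is a β-hydroxy ketone to C8 that can open by retro-aldol), the terminal allyl alkene (it cannot coexist with an olefin oxidation elsewhere) and the electron-rich veratryl ring. The difficulty is the crowded cyclopentanone: an oxygen-bearing quaternary C5 sits between the aryl-bearing C6 and the oxygenated C4, a second quaternary centre sits at C1, and C3, C4 and C8 must be kept at three different oxidation patterns. The strategy rests on the ring C1–C8–C5–C6–C7. A cyclopentanone with trans substituents on C6 and C7 and a methoxy-bearing quaternary α-carbon C5 bonded to the oxygenated C4 is what a conrotatory divinyl ketone closure gives, if the oxyallyl cation is captured at C5 by a carbon nucleophile that brings C4 with its oxygen.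

## Retrosynthetic reasoning

**C4 acyl–oxygen bond (27 ⇒ 26 ⇒ 25).** The acetate is cut last, back to alcohol 26 and its silyl ether 25. The C4 oxygen is carried as a silyl ether and not as an acetal, because an acetal could only be removed with acid and the C2=C3 methyl enol ether would not survive that. Forward, buffered fluoride must free a hindered secondary alcohol without retro-aldol opening, and acylation follows with retention.

**Terminal C=C of the allyl group (25 ⇒ 24 ⇒ 23 ⇒ 22).** The allyl alkene is cut by a methylenation transform to aldehyde 24, which comes from alcohol 23 and its primary silyl ether 22. A free allyl group could not pass the olefin oxidation of step 9, so it travels as a 2-silyloxyethyl chain. Forward, the primary silyl ether must be released next to the hindered secondary one, and the aldehyde must be methylenated in the presence of the C8 ketone.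

**O–CH3 bond of the enol ether (22 ⇒ 20).** Cutting the enol ether gives diketone 20. C8 has no α-hydrogen, so only the C3 ketone can enolise. Forward, the enolate must form toward C2 and not toward C4, and must be alkylated on oxygen.

**C1–C2 bond (20 ⇒ 18).** The 1,4-relationship of the C8 and C3 carbonyls is the retron for joining two α-carbons, so the six-membered ring is opened at C1–C2 to give the monocyclic methyl ketone 18. This is the only ring bond whose cleavage leaves the cyclopentanone intact. Forward, the tether hangs from C5, so closure can only occur on one face and the bridgehead configuration at C1 follows. The coupling is planned as an oxidation of the pre-formed bis-enolate. A free α-halomethyl ketone would carry the most acidic hydrogens in the molecule and an α′-hydrogen at C4, which invites Darzens- and Favorskii-type diversions once base is added.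

**C3 carbonyl (18 ⇒ 17).** The methyl ketone is traced to the vinyl group of 17 by a Wacker transform. Forward, oxygen must go to the internal carbon although it is next to an allylic oxygen.

**C6–C7 and C4–C5 (17 ⇒ 11 + 14).** This is the key disconnection. Cutting both bonds unfolds the cyclopentanone into the cross-conjugated dienone 11 and the γ-oxygenated allylstannane 14. Four stereocentres, the ring and the oxygenated quaternary centre are formed in one operation from an acyclic precursor. Forward, a chiral Lewis acid must choose the sense of conrotation, and the stannane must capture the oxyallyl cation at C5, on the face opposite the aryl group, before a proton is lost.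

**Acyl–alkenyl bond (11 ⇒ 4 + 9).** The dienone is cut between the carbonyl carbon and the propenyl arm, giving N-methoxy-N-methylamide 4 and vinyl iodide 9 (used as vinyllithium 10). Each arm then brings its alkene geometry from a separately made, stereodefined partner. Both β-substituents must be anti to the carbonyl for the trans outcome of the conrotation.

**Styryl C=C (4 ⇒ 3 ⇒ 1 + 2).** The α-methoxy cinnamoyl unit comes from an aldol condensation of aldehyde 1 with ester 2. Ester 2 also supplies the methoxy group that ends on C5.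

**Vinyl iodide (9 ⇒ 8 ⇒ 7 ⇒ 5).** The iodide is traced through a carbon–silicon bond to alkynol 5. An intermolecular hydrometalation of this methyl-capped alkyne would put the metal on the less hindered, methyl-bearing carbon, which is the wrong atom. A temporary silicon tether on the hydroxyl group (6 ⇒ 7) forces delivery to the carbon nearer to oxygen, with syn addition.

**Stannane (14 ⇒ 12).** The allylstannane comes from allyl silyl ether 12 by metalation and stannylation at the carbon remote from oxygen.

## Alternatives that were turned down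

**Alternative 1: (4+3) cycloaddition.**
- Disconnection: C1–C2 and C4–C5 are cut, which opens the six-membered ring to the cyclopentadienone ketal A1 (diene C1=C7–C6=C5) and a three-carbon oxyallyl cation made from the chiral 2-silyloxyacrolein acetal A2 (the enantiomer that sets C1, C4 and C5 as in the target).
- Forward key step: a silyl triflate ionises A2, and the cation adds across the diene termini to give cycloadduct A3.
- For it: both bridgeheads and the whole six-membered ring arise in one convergent step. C3 and C4 arrive at the right oxidation levels, and the auxiliary on oxygen offers absolute control. On ring-forming economy it is stronger than the chosen route, which needs a separate C1–C2 closure.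
- Against it: A1 is a tetrasubstituted 5,5-dialkoxycyclopentadiene, a class that dimerises readily. Both reacting termini are fully substituted. The cation must also pick the orientation that joins its alkoxy-bearing carbon to the methoxy-bearing C5, and nothing in the structure secures that. A3 has no C6 aryl group. The C6=C7 alkene is conjugated to nothing while C8 is a ketal, so a regio- and face-selective hydroarylation would have to follow, then auxiliary removal and ketal hydrolysis.
- Comparison: the chosen strategy sets the aryl/methyl trans pair in the ring-forming event itself and uses stable acyclic precursors.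

**Alternative 2: Divinylcyclopropane Cope rearrangement.**
- Disconnection: C4–C5 is cut and C2–C7 reconnected, which leads to bicyclo[3.1.0]hexenone A4 with an endo (E)-2-acetoxy-1-methoxyvinyl group on the cyclopropane.
- Forward key step: heating A4 passes a boat transition state to the bicyclic dienone A5.
- For it: the step is thermal, reagent-free and stereospecific. Ring strain drives it, the cyclopropane configuration fixes both bridgeheads, and the enol acetate geometry fixes C4. The enol ether and the acetate are already in place. As a single step it is more dependable than the cation capture of step 8.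
- Against it: the difficulty moves into A4. Its preparation needs an endo- and enantioselective cyclopropanation of a cyclopentadienone equivalent with a heavily oxygenated vinyl carbene, with three contiguous stereocentres and a defined enol acetate geometry. A5, like A3, has no aryl group, so C6=C7 must be hydroarylated in the presence of an enol ether, an allylic acetate and a ketone.
- Comparison: the chosen route reaches its precursor in six routine steps and installs C4, C5, C6 and C7 together.

**Alternative 3: Transannular carbene-catalysed benzoin reaction.**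
- Disconnection: cutting C5–C8 unfolds both rings at once into the cycloheptenone carbaldehyde A6.
- Forward key step: a triazolium-derived carbene turns the aldehyde carbon C8 into an acyl anion equivalent that adds across the seven-membered ring to the C5 ketone and gives acyloin A7, the O-demethyl target.
- For it: every substituent, the allyl group included, is in place before the key step. The conditions are mild, and two rings close in one operation, which the chosen route cannot match.
- Against it: A6 is a seven-membered ring with four stereocentres, one a quaternary carbon bearing the aldehyde, and making it should take longer than the whole sequence to 11. The aldehyde is neopentyl, so carbene addition is slow. The acceptor ketone is flanked by an α-acetoxy group and an epimerisable benzylic carbon, and both are exposed to the base that forms the carbene. Nothing in the ring secures the transannular facial selectivity. The tertiary bridgehead alcohol of A7 would then have to be methylated next to a ketone and an acetate, where base invites retro-benzoin cleavage and acyl migration.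
- Comparison: the chosen route carries the C5 methoxy group from the first step, where it comes from 2.

Key step: step 8

Remark on the chemistry: bicyclic compounds are named with the atom numbering fixed in the analysis (C1 = allyl-bearing bridgehead), also where nomenclature rules would number from the other bridgehead.

Remark on the chemistry: descriptor changes at C4 (17 to 18, 20 to 22) and at C1 (20 to 22) come from changed substituent priorities only; no centre is inverted after step 8.

Remark on the chemistry: the sense of induction of the scandium–pybox complex cannot be derived with certainty; the ligand enantiomer that gives the (6S,7R) series in step 8 is assigned by a test reaction.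

## Route

Step 1
Reactants: 1 3,4-dimethoxybenzaldehyde; 2 methyl 2-methoxyacetate
Product: 3 methyl (Z)-3-(3,4-dimethoxyphenyl)-2-methoxyprop-2-enoate
Conditions: NaOMe, MeOH, 0 °C → reflux
Reagents that add atoms: none
Why: Aldol condensation of the ester enolate with a non-enolisable aryl aldehyde, followed by E1cB loss of hydroxide. The (Z)-alkene, with the aryl group trans to the ester carbonyl, is the thermodynamically favoured isomer and is the geometry needed for an outward aryl group in step 8.

Step 2
Reactants: 3 methyl (Z)-3-(3,4-dimethoxyphenyl)-2-methoxyprop-2-enoate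
Product: 4 (Z)-3-(3,4-dimethoxyphenyl)-N,2-dimethoxy-N-methylprop-2-enamide
Conditions: MeNHOMe·HCl, i-PrMgCl, THF, −20 → 0 °C
Reagents that add atoms: N,O-dimethylhydroxylamine hydrochloride, CNOC.Cl
Why: Aminolysis of the ester by the chloromagnesium amide formed in the flask gives the N-methoxy-N-methylamide without touching the enol ether double bond. This amide will stop at the ketone stage in step 6.

Step 3
Reactants: 5 pent-3-yn-1-ol
Product: 7 (E)-3-ethylidene-2,2-dimethyl-1,2-oxasilolane, via dimethylsilyl ether 6 (not isolated)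
Conditions: (HMe2Si)2NH, neat, 60 °C; then Pt2[(CH2=CHSiMe2)2O]3 (0.5 mol%), THF, rt
Reagents that add atoms: 1,1,3,3-tetramethyldisilazane, C[SiH](C)N[SiH](C)C
Why: O-Silylation is followed by intramolecular hydrosilylation with a zerovalent platinum catalyst; the short tether enforces 5-exo-dig delivery of silicon to the alkyne carbon nearer to oxygen. Syn addition places the new vinylic hydrogen cis to silicon, so the methyl group ends cis to the CH2CH2O chain.

Step 4
Reactants: 7 (E)-3-ethylidene-2,2-dimethyl-1,2-oxasilolane
Product: 8 (E)-3-iodopent-3-en-1-ol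
Conditions: N-iodosuccinimide, 2,6-lutidine, (CF3)2CHOH, 0 °C; then K2CO3, MeOH–H2O
Reagents that add atoms: N-iodosuccinimide, O=C1CCC(=O)N1I
Why: Electrophilic ipso-iododesilylation of a vinylsilane: iodonium attack at the silicon-bearing carbon gives a β-silyl cation that loses silicon after the least-motion rotation, so iodine replaces silicon with retention. Basic methanolysis then frees the alcohol from silicon.

Step 5
Reactants: 8 (E)-3-iodopent-3-en-1-ol
Product: 9 (E)-tert-butyl[(3-iodopent-3-en-1-yl)oxy]dimethylsilane
Conditions: TBSCl, imidazole, DMF, rt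
Reagents that add atoms: tert-butyldimethylsilyl chloride, CC(C)(C)[Si](C)(C)Cl
Why: Standard silylation of a primary alcohol. The silyl ether masks an oxygen that would otherwise trap the oxyallyl cation in step 8, and it carries the latent allyl group.

Step 6
Reactants: 9 (E)-tert-butyl[(3-iodopent-3-en-1-yl)oxy]dimethylsilane; 4 (Z)-3-(3,4-dimethoxyphenyl)-N,2-dimethoxy-N-methylprop-2-enamide
Product: 11 (1Z,4E)-4-[2-(TBS-oxy)ethyl]-1-(3,4-dimethoxyphenyl)-2-methoxyhexa-1,4-dien-3-one, via vinyllithium 10 (not isolated)
Conditions: t-BuLi (2.1 equiv), Et2O, −78 °C; then 4, THF, −78 → 0 °C; aq NH4Cl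
Reagents that add atoms: none
Why: Iodine–lithium exchange keeps the alkene geometry, and acyl substitution on the N-methoxy-N-methylamide stops at the ketone through the stable lithium chelate. Both alkene geometries of 11 are inherited from stereodefined partners, so both β-substituents are anti to the carbonyl.

Step 7
Reactants: 12 (allyloxy)(tert-butyl)dimethylsilane
Product: 14 (Z)-tert-butyldimethyl{[3-(tributylstannyl)prop-1-en-1-yl]oxy}silane, via silyloxyallyllithium 13 (not isolated)
Conditions: s-BuLi, THF, −78 °C; then Bu3SnCl, −78 °C → rt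
Reagents that add atoms: tributyltin chloride, CCCC[Sn](Cl)(CCCC)CCCC
Why: Deprotonation of the allyl silyl ether gives the oxygen-chelated (Z)-1-silyloxyallyl anion, which is stannylated at the carbon remote from oxygen. The product is a known type of reagent, a (Z)-γ-silyloxyallylstannane.

Step 8
Reactants: 11 (1Z,4E)-4-[2-(TBS-oxy)ethyl]-1-(3,4-dimethoxyphenyl)-2-methoxyhexa-1,4-dien-3-one; 14 (Z)-tert-butyldimethyl{[3-(tributylstannyl)prop-1-en-1-yl]oxy}silane
Product: 17 (2S,3S,4R,5S)-2-[(1S)-1-(TBS-oxy)prop-2-en-1-yl]-5-[2-(TBS-oxy)ethyl]-3-(3,4-dimethoxyphenyl)-2-methoxy-4-methylcyclopentan-1-one, via oxyallyl cation 15 (not isolated), via stannyl enol ether 16 (not isolated)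
Conditions: Sc(OTf)3 (1.0 equiv), 2,6-bis[cis-3a,8a-dihydro-8H-indeno[1,2-d]oxazol-2-yl]pyridine (1.1 equiv, whichever enantiomer leads to the 6S,7R series), 3 Å MS, CH2Cl2, rt; then 11, 14 (3 equiv), −20 °C → rt; aq NaHCO3
Reagents that add atoms: none
Why: Proposed new method: two-point binding of the α-methoxy ketone to the chiral Sc(OTf)3–pybox complex gives a pentadienyl cation that closes the ring C1–C8–C5–C6–C7 by thermal 4π conrotatory electrocyclisation (forming C6–C7), and the oxyallyl cation 15 is then intercepted at C5 by the γ-carbon of stannane 14 in an SE2' process (forming C4–C5); the closest known reaction types are the interrupted Nazarov cyclisation with allylsilane or allylstannane capture, the scandium–pybox-mediated enantioselective Nazarov cyclisation of α-alkoxy dienones, and the Lewis-acid addition of γ-oxygenated allylstannanes to oxocarbenium ions. Because both β-substituents of 11 are anti to the carbonyl, conrotation places the aryl group (C6) and the methyl group (C7) trans, and the chiral complex selects one sense of conrotation and so the absolute configuration of C6 and C7. C5 is set by approach of the stannane to the planar cation on the face opposite the adjacent C6 aryl group. C4 is set in an open antiperiplanar transition state in which the vinyl group lies anti to the C5–OMe oxocarbenium bond and the silyloxy group turns away from the ring carbon C6, which gives the (4S) relationship whatever the stannane geometry. C1 is set by protonation of enolate 16 on work-up, is expected to settle trans to the C7 methyl group, and is erased in step 10 in any case. The step needs capture to outrun proton loss from 15 (excess stannane, no base, non-coordinating solvent) and needs attack at C5 and not at C1, which the methoxy group secures by concentrating positive charge at C5 as an oxocarbenium ion.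

Step 9
Reactants: 17 (2S,3S,4R,5S)-2-[(1S)-1-(TBS-oxy)prop-2-en-1-yl]-5-[2-(TBS-oxy)ethyl]-3-(3,4-dimethoxyphenyl)-2-methoxy-4-methylcyclopentan-1-one
Product: 18 (2S,3S,4R,5S)-2-[(1R)-1-(TBS-oxy)-2-oxopropyl]-5-[2-(TBS-oxy)ethyl]-3-(3,4-dimethoxyphenyl)-2-methoxy-4-methylcyclopentan-1-one
Conditions: PdCl2[2-(4,5-dihydrooxazol-2-yl)quinoline] (5 mol%), AgSbF6 (12 mol%), aq t-BuOOH, CH2Cl2, 0 °C → rt
Reagents that add atoms: tert-butyl hydroperoxide, CC(C)(C)OO
Why: Tsuji–Wacker oxidation of the terminal alkene; the quinoline–oxazoline complex of divalent palladium with the hydroperoxide as oxidant gives the methyl ketone also for alkenes that carry an allylic oxygen, and it leaves the ring ketone, the silyl ethers and the arene alone. C3 reaches the ketone level and C2 becomes an enolisable methyl group.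

Step 10
Reactants: 18 (2S,3S,4R,5S)-2-[(1R)-1-(TBS-oxy)-2-oxopropyl]-5-[2-(TBS-oxy)ethyl]-3-(3,4-dimethoxyphenyl)-2-methoxy-4-methylcyclopentan-1-one
Product: 20 (1R,4R,5S,6S,7R)-4-(TBS-oxy)-1-[2-(TBS-oxy)ethyl]-6-(3,4-dimethoxyphenyl)-5-methoxy-7-methylbicyclo[3.2.1]octane-3,8-dione, via dilithium bis-enolate 19 (not isolated)
Conditions: LiN(i-Pr)2 (2.3 equiv), THF, −78 → −30 °C; then CuCl2 (2.5 equiv), DMF, −78 °C → rt
Reagents that add atoms: none
Why: Intramolecular oxidative coupling of a ketone bis-enolate mediated by divalent copper, a known route to 1,4-diketones: kinetic deprotonation takes the methyl group (C2) of the α-silyloxy ketone and the only α-hydrogen (C1) of the ring ketone, and one-electron oxidation joins C1 to C2. The six-membered ring can form only on the face of the cyclopentanone that carries the C5 side chain, which fixes the bridgehead C1 whatever its earlier configuration.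

Step 11
Reactants: 20 (1R,4R,5S,6S,7R)-4-(TBS-oxy)-1-[2-(TBS-oxy)ethyl]-6-(3,4-dimethoxyphenyl)-5-methoxy-7-methylbicyclo[3.2.1]octane-3,8-dione
Product: 22 (1S,4S,5S,6S,7R)-4-(TBS-oxy)-1-[2-(TBS-oxy)ethyl]-6-(3,4-dimethoxyphenyl)-3,5-dimethoxy-7-methylbicyclo[3.2.1]oct-2-en-8-one, via potassium enolate 21 (not isolated)
Conditions: KN(SiMe3)2, THF, −78 °C; then MeOTf, DMPU, −78 → −40 °C
Reagents that add atoms: methyl trifluoromethanesulfonate, COS(=O)(=O)C(F)(F)F
Why: O-Alkylation of a kinetic potassium enolate with a hard methylating agent in a dipolar medium. The bulky base removes a C2 hydrogen and not the hindered, silyloxy-substituted C4 hydrogen, C8 has no α-hydrogen, and C-methylation at the neopentyl-type C2 is disfavoured; C4 is not touched.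

Step 12
Reactants: 22 (1S,4S,5S,6S,7R)-4-(TBS-oxy)-1-[2-(TBS-oxy)ethyl]-6-(3,4-dimethoxyphenyl)-3,5-dimethoxy-7-methylbicyclo[3.2.1]oct-2-en-8-one
Product: 23 (1S,4S,5S,6S,7R)-4-(TBS-oxy)-6-(3,4-dimethoxyphenyl)-1-(2-hydroxyethyl)-3,5-dimethoxy-7-methylbicyclo[3.2.1]oct-2-en-8-one
Conditions: HF·pyridine, pyridine, THF, 0 °C
Reagents that add atoms: none
Why: Buffered fluoride desilylation distinguishes the unhindered primary silyl ether from the secondary one at C4, which is flanked by the quaternary C5 and the enol ether carbon. The pyridine buffer protects the acid-labile enol ether.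

Step 13
Reactants: 23 (1S,4S,5S,6S,7R)-4-(TBS-oxy)-6-(3,4-dimethoxyphenyl)-1-(2-hydroxyethyl)-3,5-dimethoxy-7-methylbicyclo[3.2.1]oct-2-en-8-one
Product: 24 2-[(1S,4S,5S,6S,7R)-4-(TBS-oxy)-6-(3,4-dimethoxyphenyl)-3,5-dimethoxy-7-methyl-8-oxobicyclo[3.2.1]oct-2-en-1-yl]acetaldehyde
Conditions: 1,1,1-triacetoxy-1,1-dihydro-1,2-benziodoxol-3(1H)-one, pyridine, CH2Cl2, 0 °C → rt
Reagents that add atoms: none
Why: Buffered periodinane oxidation of a primary alcohol to the aldehyde. The near-neutral conditions spare the enol ether and the secondary silyl ether.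

Step 14
Reactants: 24 2-[(1S,4S,5S,6S,7R)-4-(TBS-oxy)-6-(3,4-dimethoxyphenyl)-3,5-dimethoxy-7-methyl-8-oxobicyclo[3.2.1]oct-2-en-1-yl]acetaldehyde
Product: 25 (1S,4S,5S,6S,7R)-1-allyl-4-(TBS-oxy)-6-(3,4-dimethoxyphenyl)-3,5-dimethoxy-7-methylbicyclo[3.2.1]oct-2-en-8-one
Conditions: Ph3PCH3Br, KN(SiMe3)2, THF, 0 °C; then 24, −78 → 0 °C
Reagents that add atoms: methyltriphenylphosphonium bromide, C[P+](c1ccccc1)(c1ccccc1)c1ccccc1.[Br-]
Why: Wittig methylenation; the aldehyde reacts far faster than the C8 ketone, which is shielded by two quaternary α-carbons. The two-carbon chain becomes the allyl group only after all olefin-oxidising steps are past.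

Step 15
Reactants: 25 (1S,4S,5S,6S,7R)-1-allyl-4-(TBS-oxy)-6-(3,4-dimethoxyphenyl)-3,5-dimethoxy-7-methylbicyclo[3.2.1]oct-2-en-8-one
Product: 26 (1S,4S,5S,6S,7R)-1-allyl-6-(3,4-dimethoxyphenyl)-4-hydroxy-3,5-dimethoxy-7-methylbicyclo[3.2.1]oct-2-en-8-one
Conditions: Bu4NF, AcOH (1:1), THF, 0 °C → rt
Reagents that add atoms: none
Why: Fluoride cleavage of the remaining silyl ether. Acetic acid buffers the medium so that the liberated β-hydroxy ketone does not sit as a free alkoxide (retro-aldol), while the enol ether sees no strong acid.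

Step 16
Reactants: 26 (1S,4S,5S,6S,7R)-1-allyl-6-(3,4-dimethoxyphenyl)-4-hydroxy-3,5-dimethoxy-7-methylbicyclo[3.2.1]oct-2-en-8-one
Product: 27 (1S,4S,5S,6S,7R)-1-allyl-6-(3,4-dimethoxyphenyl)-3,5-dimethoxy-7-methyl-8-oxobicyclo[3.2.1]oct-2-en-4-yl acetate
Conditions: Ac2O, pyridine, 4-(dimethylamino)pyridine (cat.), CH2Cl2, rt
Reagents that add atoms: acetic anhydride, CC(=O)OC(C)=O
Why: Standard acylation of a secondary alcohol with nucleophilic catalysis, with retention at C4. Placing it last keeps the acetate away from enolates, ylide and fluoride.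

## Compound list

1 | 3,4-dimethoxybenzaldehyde | COc1ccc(C=O)cc1OC | starting material
2 | methyl 2-methoxyacetate | COCC(=O)OC | starting material
3 | methyl (Z)-3-(3,4-dimethoxyphenyl)-2-methoxyprop-2-enoate | COC(=O)/C(OC)=C/c1ccc(OC)c(OC)c1 | intermediate
4 | (Z)-3-(3,4-dimethoxyphenyl)-N,2-dimethoxy-N-methylprop-2-enamide | CON(C)C(=O)/C(OC)=C/c1ccc(OC)c(OC)c1 | intermediate
5 | pent-3-yn-1-ol | CC#CCCO | starting material
6 | dimethyl(pent-3-yn-1-yloxy)silane | CC#CCCO[SiH](C)C | intermediate
7 | (E)-3-ethylidene-2,2-dimethyl-1,2-oxasilolane | C/C=C1\CCO[Si]1(C)C | intermediate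
8 | (E)-3-iodopent-3-en-1-ol | C/C=C(/I)CCO | intermediate
9 | (E)-tert-butyl[(3-iodopent-3-en-1-yl)oxy]dimethylsilane | C/C=C(/I)CCO[Si](C)(C)C(C)(C)C | intermediate
10 | (Z)-{5-[(tert-butyldimethylsilyl)oxy]pent-2-en-3-yl}lithium | C/C=C(/[Li])CCO[Si](C)(C)C(C)(C)C | intermediate
11 | (1Z,4E)-4-{2-[(tert-butyldimethylsilyl)oxy]ethyl}-1-(3,4-dimethoxyphenyl)-2-methoxyhexa-1,4-dien-3-one | CC(C)(C)[Si](C)(C)OCC/C(=C\C)C(=O)/C(OC)=C/c1ccc(OC)c(OC)c1 | intermediate
12 | (allyloxy)(tert-butyl)dimethylsilane | C=CCO[Si](C)(C)C(C)(C)C | starting material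
13 | (Z)-1-[(tert-butyldimethylsilyl)oxy]allyllithium (delocalised, drawn as the γ-lithio form) | [Li]C/C=C\O[Si](C)(C)C(C)(C)C | intermediate
14 | (Z)-tert-butyldimethyl{[3-(tributylstannyl)prop-1-en-1-yl]oxy}silane | CCCC[Sn](CCCC)(CCCC)C/C=C\O[Si](C)(C)C(C)(C)C | intermediate
15 | scandium-bound 2-oxidocyclopentenylium (oxyallyl) cation from 11, drawn without metal and ligand; C6 aryl and C7 methyl trans | CO[C+]1C([O-])=C(CCO[Si](C)(C)C(C)(C)C)[C@H](C)[C@H]1c1ccc(OC)c(OC)c1 | intermediate
16 | tributylstannyl enol ether (C1=C8) of 17 | C=C[C@H](O[Si](C)(C)C(C)(C)C)[C@]1(OC)C(O[Sn](CCCC)(CCCC)CCCC)=C(CCO[Si](C)(C)C(C)(C)C)[C@H](C)[C@H]1c1ccc(OC)c(OC)c1 | intermediate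
17 | (2S,3S,4R,5S)-2-[(1S)-1-{[tert-butyl(dimethyl)silyl]oxy}prop-2-en-1-yl]-5-(2-{[tert-butyl(dimethyl)silyl]oxy}ethyl)-3-(3,4-dimethoxyphenyl)-2-methoxy-4-methylcyclopentan-1-one | C=C[C@H](O[Si](C)(C)C(C)(C)C)[C@]1(OC)C(=O)[C@@H](CCO[Si](C)(C)C(C)(C)C)[C@H](C)[C@H]1c1ccc(OC)c(OC)c1 | intermediate
18 | (2S,3S,4R,5S)-2-[(1R)-1-{[tert-butyl(dimethyl)silyl]oxy}-2-oxopropyl]-5-(2-{[tert-butyl(dimethyl)silyl]oxy}ethyl)-3-(3,4-dimethoxyphenyl)-2-methoxy-4-methylcyclopentan-1-one | CC(=O)[C@H](O[Si](C)(C)C(C)(C)C)[C@]1(OC)C(=O)[C@@H](CCO[Si](C)(C)C(C)(C)C)[C@H](C)[C@H]1c1ccc(OC)c(OC)c1 | intermediate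
19 | dilithium bis-enolate of 18 (C1=C8 and C2=C3) | C=C(O[Li])[C@H](O[Si](C)(C)C(C)(C)C)[C@]1(OC)C(O[Li])=C(CCO[Si](C)(C)C(C)(C)C)[C@H](C)[C@H]1c1ccc(OC)c(OC)c1 | intermediate
20 | (1R,4R,5S,6S,7R)-4-{[tert-butyl(dimethyl)silyl]oxy}-1-(2-{[tert-butyl(dimethyl)silyl]oxy}ethyl)-6-(3,4-dimethoxyphenyl)-5-methoxy-7-methylbicyclo[3.2.1]octane-3,8-dione | CC(C)(C)[Si](C)(C)OCC[C@]12CC(=O)[C@H](O[Si](C)(C)C(C)(C)C)[C@](OC)(C1=O)[C@H](c1ccc(OC)c(OC)c1)[C@H]2C | intermediate
21 | potassium C2=C3 enolate of 20 | CC(C)(C)[Si](C)(C)OCC[C@]12C=C(O[K])[C@H](O[Si](C)(C)C(C)(C)C)[C@](OC)(C1=O)[C@H](c1ccc(OC)c(OC)c1)[C@H]2C | intermediate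
22 | (1S,4S,5S,6S,7R)-4-{[tert-butyl(dimethyl)silyl]oxy}-1-(2-{[tert-butyl(dimethyl)silyl]oxy}ethyl)-6-(3,4-dimethoxyphenyl)-3,5-dimethoxy-7-methylbicyclo[3.2.1]oct-2-en-8-one | CC(C)(C)[Si](C)(C)OCC[C@]12C=C(OC)[C@H](O[Si](C)(C)C(C)(C)C)[C@](OC)(C1=O)[C@H](c1ccc(OC)c(OC)c1)[C@H]2C | intermediate
23 | (1S,4S,5S,6S,7R)-4-{[tert-butyl(dimethyl)silyl]oxy}-6-(3,4-dimethoxyphenyl)-1-(2-hydroxyethyl)-3,5-dimethoxy-7-methylbicyclo[3.2.1]oct-2-en-8-one | OCC[C@]12C=C(OC)[C@H](O[Si](C)(C)C(C)(C)C)[C@](OC)(C1=O)[C@H](c1ccc(OC)c(OC)c1)[C@H]2C | intermediate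
24 | 2-[(1S,4S,5S,6S,7R)-4-{[tert-butyl(dimethyl)silyl]oxy}-6-(3,4-dimethoxyphenyl)-3,5-dimethoxy-7-methyl-8-oxobicyclo[3.2.1]oct-2-en-1-yl]acetaldehyde | O=CC[C@]12C=C(OC)[C@H](O[Si](C)(C)C(C)(C)C)[C@](OC)(C1=O)[C@H](c1ccc(OC)c(OC)c1)[C@H]2C | intermediate
25 | (1S,4S,5S,6S,7R)-1-allyl-4-{[tert-butyl(dimethyl)silyl]oxy}-6-(3,4-dimethoxyphenyl)-3,5-dimethoxy-7-methylbicyclo[3.2.1]oct-2-en-8-one | C=CC[C@]12C=C(OC)[C@H](O[Si](C)(C)C(C)(C)C)[C@](OC)(C1=O)[C@H](c1ccc(OC)c(OC)c1)[C@H]2C | intermediate
26 | (1S,4S,5S,6S,7R)-1-allyl-6-(3,4-dimethoxyphenyl)-4-hydroxy-3,5-dimethoxy-7-methylbicyclo[3.2.1]oct-2-en-8-one | C=CC[C@]12C=C(OC)[C@H](O)[C@](OC)(C1=O)[C@H](c1ccc(OC)c(OC)c1)[C@H]2C | intermediate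
27 | (1S,4S,5S,6S,7R)-1-allyl-6-(3,4-dimethoxyphenyl)-3,5-dimethoxy-7-methyl-8-oxobicyclo[3.2.1]oct-2-en-4-yl acetate | C=CC[C@]12C=C(OC)[C@H](OC(C)=O)[C@](OC)(C1=O)[C@H](c1ccc(OC)c(OC)c1)[C@H]2C | target

## Step count and least certain steps

Total: 16 steps. Longest linear sequence: 13 steps (5 → 7 → 8 → 9 → 11 → 17 → 18 → 20 → 22 → 23 → 24 → 25 → 26 → 27; steps 3–6 and 8–16).

**Step 8 (key step, the one step beyond established precedent).**
- What may go wrong: the oxyallyl cation may lose a proton toward C6 before the stannane arrives, which ends the reaction at a cyclopentenone. Capture may occur at C1 instead of C5. The stannane may react through its enol-ether carbon, or add to the Lewis-acid-activated dienone before cyclisation. The topicity at C4 may be the wrong one, because the open transition state is only weakly biased. The induction by the chiral complex may be low, because the capture adds a step that can erode it.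
- Fallback, with known reactions only, from 11 back to 17: dienone 11 is cyclised with the same Sc(OTf)3–pybox complex without a nucleophile, a known enantioselective Nazarov cyclisation of α-alkoxy dienones, and proton loss toward C6 gives cyclopentenone F1. Dissolving-metal reduction (Li, NH3/THF, −78 °C, one equivalent of t-BuOH) protonates the benzylic C6 to the more stable arrangement with aryl trans to methyl and leaves the lithium enolate on the methoxy-bearing side; Me3SiCl traps it as silyl enol ether F2. A Mukaiyama aldol addition of F2 to acrolein (BF3·OEt2, CH2Cl2, −78 °C) forms C4–C5 on the face anti to the aryl group and gives allylic alcohol F3. Silylation (TBSOTf, 2,6-lutidine) returns to 17.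

**Step 10.**
- What may go wrong: the second enolisation at the hindered C1 methine may be incomplete. The enolate radicals may couple between molecules, or be chlorinated or dehydrogenated by the copper salt, instead of closing the strained bridged ring.
- Fallback, from 18 back to 20: the closure is made stepwise. Kinetic enolisation of the methyl ketone with internal quench (LiN(SiMe3)2, Me3SiCl, THF, −78 °C) gives trimethylsilyl enol ether F4; N-bromosuccinimide converts it into bromomethyl ketone F5; KOt-Bu in t-BuOH/THF at 0 °C then forms the C1 enolate reversibly, and it displaces bromide to give 20.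

**Step 11.**
- What may go wrong: methylation may occur on carbon instead of oxygen. Enolisation may go toward C4, which would give the regioisomeric enol ether or epimerise C4.
- Fallback, from 20 back to 22: the enol ether is made without an enolate. Aprotic ketalisation of the C3 ketone (MeOSiMe3, Me3SiOTf cat., CH2Cl2, −78 °C; C8 is too hindered to react) gives dimethyl ketal F6. Treatment with Me3SiOTf and i-Pr2NEt ionises it to the oxocarbenium ion, and the hindered amine removes a proton from the less hindered C2 to give 22.

**Step 4.**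
- What may go wrong: the silicon carries an oxygen substituent, which weakens β-silyl stabilisation, so the ipso substitution may be slow. The alkene geometry may erode through addition–elimination.
- Fallback, from 4 back to 11, bypassing steps 3–6: the ethylidene arm is built by aldol condensation. The Grignard reagent F7, made from commercial (3-bromopropoxy)(tert-butyl)dimethylsilane and magnesium, adds to amide 4 to give ketone F8. Its lithium enolate (LiN(i-Pr)2, THF, −78 °C; only the α′-CH2 can be deprotonated) adds to acetaldehyde to give aldol F9. Mesylation (MsCl, Et3N) gives mesylate F10, and E1cB elimination with DBU gives 11 as the more stable (E)-isomer, with methyl trans to the carbonyl.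

## Further compounds

F1 | step 8 | (4S,5S)-5-(2-{[tert-butyl(dimethyl)silyl]oxy}ethyl)-3-(3,4-dimethoxyphenyl)-2-methoxy-4-methylcyclopent-2-en-1-one | COC1=C(c2ccc(OC)c(OC)c2)[C@@H](C)[C@H](CCO[Si](C)(C)C(C)(C)C)C1=O
F2 | step 8 | {[(3S,4S,5S)-5-(2-{[tert-butyl(dimethyl)silyl]oxy}ethyl)-3-(3,4-dimethoxyphenyl)-2-methoxy-4-methylcyclopent-1-en-1-yl]oxy}trimethylsilane | COC1=C(O[Si](C)(C)C)[C@@H](CCO[Si](C)(C)C(C)(C)C)[C@H](C)[C@H]1c1ccc(OC)c(OC)c1
F3 | step 8 | (2S,3S,4R,5S)-5-(2-{[tert-butyl(dimethyl)silyl]oxy}ethyl)-3-(3,4-dimethoxyphenyl)-2-[(1S)-1-hydroxyprop-2-en-1-yl]-2-methoxy-4-methylcyclopentan-1-one | C=C[C@H](O)[C@]1(OC)C(=O)[C@@H](CCO[Si](C)(C)C(C)(C)C)[C@H](C)[C@H]1c1ccc(OC)c(OC)c1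
F4 | step 10 | trimethylsilyl enol ether (C2=C3) of methyl ketone 18, ring configuration as in 18 | C=C(O[Si](C)(C)C)[C@H](O[Si](C)(C)C(C)(C)C)[C@]1(OC)C(=O)[C@@H](CCO[Si](C)(C)C(C)(C)C)[C@H](C)[C@H]1c1ccc(OC)c(OC)c1
F5 | step 10 | (2S,3S,4R,5S)-2-[(1R)-3-bromo-1-{[tert-butyl(dimethyl)silyl]oxy}-2-oxopropyl]-5-(2-{[tert-butyl(dimethyl)silyl]oxy}ethyl)-3-(3,4-dimethoxyphenyl)-2-methoxy-4-methylcyclopentan-1-one | BrCC(=O)[C@H](O[Si](C)(C)C(C)(C)C)[C@]1(OC)C(=O)[C@@H](CCO[Si](C)(C)C(C)(C)C)[C@H](C)[C@H]1c1ccc(OC)c(OC)c1
F6 | step 11 | (1R,4R,5S,6S,7R)-4-{[tert-butyl(dimethyl)silyl]oxy}-1-(2-{[tert-butyl(dimethyl)silyl]oxy}ethyl)-6-(3,4-dimethoxyphenyl)-3,3,5-trimethoxy-7-methylbicyclo[3.2.1]octan-8-one | CC(C)(C)[Si](C)(C)OCC[C@]12CC(OC)(OC)[C@H](O[Si](C)(C)C(C)(C)C)[C@](OC)(C1=O)[C@H](c1ccc(OC)c(OC)c1)[C@H]2C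
F7 | step 4 | {3-[(tert-butyldimethylsilyl)oxy]propyl}magnesium bromide | CC(C)(C)[Si](C)(C)OCCC[Mg]Br
F8 | step 4 | (Z)-6-[(tert-butyldimethylsilyl)oxy]-1-(3,4-dimethoxyphenyl)-2-methoxyhex-1-en-3-one | CC(C)(C)[Si](C)(C)OCCCC(=O)/C(OC)=C/c1ccc(OC)c(OC)c1
F9 | step 4 | (Z)-4-{2-[(tert-butyldimethylsilyl)oxy]ethyl}-1-(3,4-dimethoxyphenyl)-5-hydroxy-2-methoxyhex-1-en-3-one (mixture of diastereomers at C4 and C5) | CC(O)C(CCO[Si](C)(C)C(C)(C)C)C(=O)/C(OC)=C/c1ccc(OC)c(OC)c1
F10 | step 4 | methanesulfonate of F9 (mixture of diastereomers) | CC(OS(C)(=O)=O)C(CCO[Si](C)(C)C(C)(C)C)C(=O)/C(OC)=C/c1ccc(OC)c(OC)c1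
A1 | alternative 1 | tert-butyldimethyl[2-(4,5,5-trimethoxy-2-methylcyclopenta-1,3-dien-1-yl)ethoxy]silane | COC1=CC(C)=C(CCO[Si](C)(C)C(C)(C)C)C1(OC)OC
A2 | alternative 1 | {[3,3-bis(1-phenylethoxy)prop-1-en-2-yl]oxy}triethylsilane (one enantiomer; the structures of A2 and A3 do not show the hand of the auxiliary) | C=C(O[Si](CC)(CC)CC)C(OC(C)c1ccccc1)OC(C)c1ccccc1
A3 | alternative 1 | 1-(2-{[tert-butyl(dimethyl)silyl]oxy}ethyl)-5,8,8-trimethoxy-7-methyl-4-(1-phenylethoxy)bicyclo[3.2.1]oct-6-en-3-one, C1, C4 and C5 arranged as in the target | CC(C)(C)[Si](C)(C)OCC[C@]12CC(=O)[C@H](OC(C)c3ccccc3)[C@](OC)(C1(OC)OC)C=C2C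
A4 | alternative 2 | 6-endo-[(E)-2-acetoxy-1-methoxyethenyl]-1-(2-{[tert-butyl(dimethyl)silyl]oxy}ethyl)-3-methoxy-5-methylbicyclo[3.1.0]hex-3-en-2-one | CC(C)(C)[Si](C)(C)OCC[C@]12C(=O)C(OC)=C[C@@]1(C)[C@H]2/C(OC)=C\OC(C)=O
A5 | alternative 2 | 1-(2-{[tert-butyl(dimethyl)silyl]oxy}ethyl)-3,5-dimethoxy-7-methyl-8-oxobicyclo[3.2.1]octa-2,6-dien-4-yl acetate, C1, C4 and C5 arranged as in the target | CC(C)(C)[Si](C)(C)OCC[C@]12C=C(OC)[C@H](OC(C)=O)[C@](OC)(C1=O)C=C2C
A6 | alternative 3 | 4-acetoxy-1-allyl-6-(3,4-dimethoxyphenyl)-3-methoxy-7-methyl-5-oxocyclohept-2-ene-1-carbaldehyde (target numbering, formyl carbon = C8) | C=CC[C@@]1(C=O)C=C(OC)[C@H](OC(C)=O)C(=O)[C@H](c2ccc(OC)c(OC)c2)[C@H]1C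
A7 | alternative 3 | 1-allyl-6-(3,4-dimethoxyphenyl)-5-hydroxy-3-methoxy-7-methyl-8-oxobicyclo[3.2.1]oct-2-en-4-yl acetate (O-demethyl target, all centres arranged as in the target) | C=CC[C@]12C=C(OC)[C@H](OC(C)=O)[C@](O)(C1=O)[C@H](c1ccc(OC)c(OC)c1)[C@H]2C
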